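**Strategy**

- Numbering follows the cembrane skeleton: C-1 ring-fusion CH, C-2 lactone O–CH, C-13 acetoxy CH, C-14 the CH2 between C-13 and C-1, C-15/C-16/C-17 the C(=CH2)–C(=O) unit of the lactone.
- Enabling feature: C-2 through C-13 of the 14-membered ring are the C-1 to C-12 backbone of (E,E)-farnesol with oxygen at each allylic terminus. The cis-fused α-methylene-γ-butyrolactone on C-1–C-2 is what a C-2 aldehyde gives with a 2-(alkoxycarbonyl)allyl metal whose γ-carbon C-1 is already bonded to C-14, so making C-1–C-2 closes the carbocycle and releases the alkoxide that closes the lactone.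
- Retrosynthesis: O–C-16 (lactone) and C-1–C-2 (ring) are cut in one operation to an acyclic enal carrying a 2-(methoxycarbonyl)allyl carbonate; then the C-1=C-15 olefin (cross-metathesis) and the C-13–C-14 bond (carbonyl allylation) are cut, leaving (2E,6E)-farnesol, allyl acetate and methyl 2-(hydroxymethyl)acrylate.
- Forward: farnesol is protected and oxidised at its terminal E methyl group (future C-13); the chain is lengthened first at C-13–C-14, then at C-1=C-15; the last step forms the 14-membered carbocycle and, directly after it, the five-membered lactone.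
- Stereochemistry: C-13 (R) is set by the chiral iridium catalyst of the first allylation; C-1 and C-2 (S,S, cis) are set together in the last step, the relative configuration by a chair transition state and the absolute one by the chiral bisphosphine; the three E ring olefins are those of farnesol.

Key step: step 9

Assumption: the ligand antipodes written ((R)-BINAP in step 3, (R)-SEGPHOS in step 9) are assigned by analogy with the usual sense of induction of these iridium catalysts; if the Mosher esters of the step-3 alcohol show the opposite sense, the mirror-image ligand is used with no other change.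

**Step 1**
Reactants: 1 (2E,6E)-farnesol
Product: 2 tert-butyldimethylsilyl ether of (2E,6E)-farnesol
Conditions: TBSCl, imidazole, CH2Cl2, 0 °C to rt
Reagents that add atoms: tert-butyldimethylsilyl chloride, CC(C)(C)[Si](C)(C)Cl
Why: Routine imidazole-promoted silylation of a primary allylic alcohol gives an ether that should survive the selenium oxidation, the hot, weakly basic iridium allylation and the metathesis, and can later be removed by fluoride without base.

**Step 2**
Reactants: 2 tert-butyldimethylsilyl ether of (2E,6E)-farnesol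
Product: 3 (2E,6E,10E)-12-(tert-butyldimethylsilyloxy)-2,6,10-trimethyldodeca-2,6,10-trien-1-ol
Conditions: SeO2 (cat.), t-BuOOH, salicylic acid (cat.), CH2Cl2, 0 °C to rt
Reagents that add atoms: selenium dioxide, O=[Se]=O (delivers the oxygen atom and is re-oxidised by tert-butyl hydroperoxide, CC(C)(C)OO)
Why: Catalytic SeO2/t-BuOOH allylic oxidation (ene reaction, then [2,3]-sigmatropic shift) should attack the most electron-rich and least hindered terminal trisubstituted olefin at its E methyl group, as is usual for farnesyl derivatives, and is stopped short of full conversion to limit over-oxidation to the enal.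

**Step 3**
Reactants: 3 (2E,6E,10E)-12-(tert-butyldimethylsilyloxy)-2,6,10-trimethyldodeca-2,6,10-trien-1-ol; 4 allyl acetate
Product: 5 (4R,5E,9E,13E)-15-(tert-butyldimethylsilyloxy)-5,9,13-trimethylpentadeca-1,5,9,13-tetraen-4-ol
Conditions: [Ir(cod)Cl]2 (2.5 mol%), (R)-BINAP (5 mol%), 3-nitrobenzoic acid (10 mol%), Cs2CO3 (20 mol%), 4 (excess), THF, 100 °C (sealed tube)
Reagents that add atoms: none
Why: Krische allylation (iridium-catalysed transfer-hydrogenative carbonyl allylation from the alcohol oxidation level): the primary allylic alcohol is dehydrogenated to the enal, which is allylated through a closed chair by the cyclometallated (R)-BINAP π-allyliridium complex so that C-13 is expected as R under catalyst control, while the secondary alcohol formed is not dehydrogenated and so cannot racemise.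

**Step 4**
Reactants: 5 (4R,5E,9E,13E)-15-(tert-butyldimethylsilyloxy)-5,9,13-trimethylpentadeca-1,5,9,13-tetraen-4-ol
Product: 6 (4R,5E,9E,13E)-15-(tert-butyldimethylsilyloxy)-5,9,13-trimethylpentadeca-1,5,9,13-tetraen-4-yl acetate
Conditions: Ac2O, DMAP (cat.), pyridine, 0 °C to rt
Reagents that add atoms: acetic anhydride, CC(=O)OC(C)=O
Why: DMAP-catalysed acylation of the secondary allylic alcohol proceeds with retention at C-13 and installs the acetate of the target before any base-sensitive carbonate is present.

**Step 5**
Reactants: 7 methyl 2-(hydroxymethyl)acrylate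
Product: 8 methyl 2-[(tert-butoxycarbonyloxy)methyl]acrylate
Conditions: Boc2O, DMAP (cat.), CH2Cl2, 0 °C to rt
Reagents that add atoms: di-tert-butyl dicarbonate, CC(C)(C)OC(=O)OC(=O)OC(C)(C)C
Why: DMAP-catalysed O-tert-butoxycarbonylation of the primary allylic alcohol gives the carbonate leaving group that iridium will later ionise.

**Step 6**
Reactants: 6 (4R,5E,9E,13E)-15-(tert-butyldimethylsilyloxy)-5,9,13-trimethylpentadeca-1,5,9,13-tetraen-4-yl acetate; 8 methyl 2-[(tert-butoxycarbonyloxy)methyl]acrylate
Product: 9 methyl (2E,5R,6E,10E,14E)-5-acetoxy-2-[(tert-butoxycarbonyloxy)methyl]-16-(tert-butyldimethylsilyloxy)-6,10,14-trimethylhexadeca-2,6,10,14-tetraenoate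
Conditions: second-generation Hoveyda–Grubbs catalyst RuCl2(H2IMes)(=CH-C6H4-2-O-i-Pr) (cat., in portions), 8 (excess), 1,4-benzoquinone (cat.), CH2Cl2, 40 °C
Reagents that add atoms: none
Why: Olefin cross-metathesis of a terminal alkene with an excess of a slowly homodimerising 1,1-disubstituted acrylate, a pairing established for methacrylate-type partners, should give the trisubstituted enoate with the chain trans to the ester, while the trisubstituted chain olefins and the homoallylic acetate stay out of the reaction and either olefin geometry would serve step 9.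

**Step 7**
Reactants: 9 methyl (2E,5R,6E,10E,14E)-5-acetoxy-2-[(tert-butoxycarbonyloxy)methyl]-16-(tert-butyldimethylsilyloxy)-6,10,14-trimethylhexadeca-2,6,10,14-tetraenoate
Product: 10 methyl (2E,5R,6E,10E,14E)-5-acetoxy-2-[(tert-butoxycarbonyloxy)methyl]-16-hydroxy-6,10,14-trimethylhexadeca-2,6,10,14-tetraenoate
Conditions: HF·pyridine, pyridine, THF, 0 °C to rt
Reagents that add atoms: none
Why: Fluoride cleavage of the primary allylic silyl ether under buffered, non-basic conditions should leave the acetate, the allylic carbonate and the enoate untouched.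

**Step 8**
Reactants: 10 methyl (2E,5R,6E,10E,14E)-5-acetoxy-2-[(tert-butoxycarbonyloxy)methyl]-16-hydroxy-6,10,14-trimethylhexadeca-2,6,10,14-tetraenoate
Product: 11 methyl (2E,5R,6E,10E,14E)-5-acetoxy-2-[(tert-butoxycarbonyloxy)methyl]-6,10,14-trimethyl-16-oxohexadeca-2,6,10,14-tetraenoate (seco enal)
Conditions: MnO2 (activated, excess), CH2Cl2, rt
Reagents that add atoms: none
Why: Activated MnO2 oxidises only the primary allylic alcohol, without acid or base, to the E enal and should not affect the carbonate, the acetate or C-13.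

**Step 9**
Reactants: 11 methyl (2E,5R,6E,10E,14E)-5-acetoxy-2-[(tert-butoxycarbonyloxy)methyl]-6,10,14-trimethyl-16-oxohexadeca-2,6,10,14-tetraenoate (seco enal)
Product: 13 (1S,2S,3E,7E,11E,13R)-13-acetoxycembra-3,7,11,15(17)-tetraen-16,2-olide (target CNP0182196.1), via macrocyclic hydroxy ester 12 (not isolated)
Conditions: [Ir(cod)Cl]2 (5 mol%), (R)-SEGPHOS (10 mol%), 4-chloro-3-nitrobenzoic acid (20 mol%), Cs2CO3 (40 mol%), i-PrOH (2 equiv), THF, 70 °C; 11 added by syringe pump over 12 h (final about 0.003 M)
Reagents that add atoms: none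
Why: Proposed new method: the ortho-cyclometallated iridium C,O-benzoate formed in situ is reduced by 2-propanol and Cs2CO3 to an anionic monovalent iridium species, which ionises the ester-activated primary allylic carbonate of 11 (CO2 and tert-butoxide leave) to a trivalent π-allyliridium complex; its σ-allyl form, with iridium on C-17 and C-14 cis to the CH2–Ir arm, binds the C-2 aldehyde and delivers C-1 to it with allylic transposition through a closed six-membered chair, the C-2 alkoxide (12) then acylates the neighbouring methyl ester, and 2-propanol regenerates the iridium hydride. The closest known reaction type is the intermolecular iridium-catalysed transfer-hydrogenative 2-(alkoxycarbonyl)allylation of aldehydes or primary alcohols to α-methylene-γ-butyrolactones, supported by the CrCl2- or zinc-mediated intramolecular additions of 2-(bromomethyl)acrylates to aldehydes that close 14-membered cembranolide rings; untested here are a γ-substituted donor and an intramolecular, macrocycle-forming addition. The 14-membered carbocycle closes by intramolecular carbonyl addition (C-1 to C-2, run under pseudo-high dilution by slow addition of 11 to the catalyst), and the five-membered lactone closes by 5-exo-trig acyl substitution of O-2 at C-16 with loss of methanol. The cis relation of H-1 and H-2 follows from the chair with C-14 pseudo-axial, imposed by the σ-allyl geometry that keeps C-14 away from the conjugated ester (so E and Z carbonates converge by π–σ–π exchange), and the absolute sense (1S,2S) comes from the (R)-SEGPHOS-bound iridium, which selects the aldehyde face and should dominate the C-13 centre. The step needs ionisation of the carbonate rather than the C-13 acetate, 1,2-addition leading only to the large ring, and syn diastereoselection; the substrate offers an ester-activated primary carbonate against a hindered secondary 2-methyl-1,3-dialkylallyl acetate, an enal without α-hydrogens whose E C-3=C-4 bond rules out small rings, and only trisubstituted, unreactive spectator olefins.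

**Compound list**

1 | (2E,6E)-farnesol | OC/C=C(\C)CC/C=C(\C)CCC=C(C)C | starting material
2 | tert-butyldimethylsilyl ether of (2E,6E)-farnesol | CC(C)(C)[Si](C)(C)OC/C=C(\C)CC/C=C(\C)CCC=C(C)C | intermediate
3 | (2E,6E,10E)-12-(tert-butyldimethylsilyloxy)-2,6,10-trimethyldodeca-2,6,10-trien-1-ol | CC(C)(C)[Si](C)(C)OC/C=C(\C)CC/C=C(\C)CC/C=C(\C)CO | intermediate
4 | allyl acetate | C=CCOC(C)=O | starting material
5 | (4R,5E,9E,13E)-15-(tert-butyldimethylsilyloxy)-5,9,13-trimethylpentadeca-1,5,9,13-tetraen-4-ol | CC(C)(C)[Si](C)(C)OC/C=C(\C)CC/C=C(\C)CC/C=C(\C)[C@H](O)CC=C | intermediate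
6 | (4R,5E,9E,13E)-15-(tert-butyldimethylsilyloxy)-5,9,13-trimethylpentadeca-1,5,9,13-tetraen-4-yl acetate | CC(C)(C)[Si](C)(C)OC/C=C(\C)CC/C=C(\C)CC/C=C(\C)[C@H](OC(C)=O)CC=C | intermediate
7 | methyl 2-(hydroxymethyl)acrylate | C=C(CO)C(=O)OC | starting material
8 | methyl 2-[(tert-butoxycarbonyloxy)methyl]acrylate | C=C(COC(=O)OC(C)(C)C)C(=O)OC | intermediate
9 | methyl (2E,5R,6E,10E,14E)-5-acetoxy-2-[(tert-butoxycarbonyloxy)methyl]-16-(tert-butyldimethylsilyloxy)-6,10,14-trimethylhexadeca-2,6,10,14-tetraenoate | CC(C)(C)[Si](C)(C)OC/C=C(\C)CC/C=C(\C)CC/C=C(\C)[C@H](OC(C)=O)C/C=C(\COC(=O)OC(C)(C)C)C(=O)OC | intermediate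
10 | methyl (2E,5R,6E,10E,14E)-5-acetoxy-2-[(tert-butoxycarbonyloxy)methyl]-16-hydroxy-6,10,14-trimethylhexadeca-2,6,10,14-tetraenoate | OC/C=C(\C)CC/C=C(\C)CC/C=C(\C)[C@H](OC(C)=O)C/C=C(\COC(=O)OC(C)(C)C)C(=O)OC | intermediate
11 | methyl (2E,5R,6E,10E,14E)-5-acetoxy-2-[(tert-butoxycarbonyloxy)methyl]-6,10,14-trimethyl-16-oxohexadeca-2,6,10,14-tetraenoate (seco enal) | O=C/C=C(\C)CC/C=C(\C)CC/C=C(\C)[C@H](OC(C)=O)C/C=C(\COC(=O)OC(C)(C)C)C(=O)OC | intermediate
12 | methyl 2-[(1S,2S,3E,7E,11E,13R)-13-acetoxy-2-hydroxy-4,8,12-trimethylcyclotetradeca-3,7,11-trien-1-yl]acrylate (macrocyclic hydroxy ester, not isolated) | O[C@H]1/C=C(\C)CC/C=C(\C)CC/C=C(\C)[C@H](OC(C)=O)C[C@H]1C(=C)C(=O)OC | intermediate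
13 | (1S,2S,3E,7E,11E,13R)-13-acetoxycembra-3,7,11,15(17)-tetraen-16,2-olide (CNP0182196.1) | C=C1C(=O)O[C@H]2/C=C(\C)CC/C=C(\C)CC/C=C(\C)[C@H](OC(C)=O)C[C@@H]12 | target

Total step count: 9. Longest linear sequence: 8 steps (1 to 13 through steps 1–4 and 6–9; step 5 is a one-step side branch).

**Steps most likely to fail**

1. Step 9 (proposed new method).
   - What may go wrong: under high dilution the allyliridium intermediate may be protonated or reduced, or may oligomerise, before the slow carbonyl addition across a 14-membered ring occurs; the macrocyclic constraint may also erode ligand control of the aldehyde face.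
   - Fallback (known chemistry), setting out from 6 and returning at 13 through 12: the silyl ether of 6 is cleaved (HF·pyridine, pyridine, THF) to (4R,5E,9E,13E)-15-hydroxy-5,9,13-trimethylpentadeca-1,5,9,13-tetraen-4-yl acetate F1, which MnO2 in CH2Cl2 oxidises to (4R,5E,9E,13E)-5,9,13-trimethyl-15-oxopentadeca-1,5,9,13-tetraen-4-yl acetate F2. Cross-metathesis of F2 with commercial methyl 2-(bromomethyl)acrylate (second-generation Hoveyda–Grubbs catalyst RuCl2(H2IMes)(=CH-C6H4-2-O-i-Pr), CH2Cl2, 40 °C; the same kind of metathesis as step 6, placed after the oxidation so that the allylic bromide never meets fluoride or pyridine) should give methyl (2Z,5R,6E,10E,14E)-5-acetoxy-2-(bromomethyl)-6,10,14-trimethyl-16-oxohexadeca-2,6,10,14-tetraenoate F3. Slow addition of F3 to excess CrCl2 in THF at rt (intramolecular Nozaki–Hiyama–Kishi-type allylation, the established ring closure of cembranolide α-methylene lactones) should give the chromium alkoxide of 12, which lactonises on work-up or with catalytic p-TsOH to 13. Here the cis lactone relies on the syn-selective cyclic transition state of the allylchromium reagent and the absolute sense at C-1/C-2 only on the C-13 centre, so a diastereomer separation may be needed.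

2. Step 6.
   - What may go wrong: the electron-poor, crowded 1,1-disubstituted acrylate may fail to enter productive metathesis, so that homodimerisation of 6 and catalyst decay prevail.
   - Fallback, setting out from 6 and returning at 9: the ester oxidation level is taken out of the metathesis. 2-Methylenepropane-1,3-diol is mono-protected (Boc2O, DMAP cat., CH2Cl2) to tert-butyl 2-(hydroxymethyl)prop-2-en-1-yl carbonate F4, an electron-neutral 1,1-disubstituted allylic olefin of the class known to cross with terminal alkenes under the same ruthenium catalyst. Cross-metathesis of 6 with F4 should give the trisubstituted allylic alcohol with C-14 cis to the carbonate arm F5 together with its geometric isomer, the allylic alcohol with C-14 trans to the carbonate arm F6; the mixture is carried on because step 9 erases this geometry in the π-allyl. MnO2 (CH2Cl2) should give the 2E enal F7 and the 2Z enal F8; Pinnick oxidation (NaClO2, NaH2PO4, 2-methyl-2-butene, t-BuOH/H2O) the 2E acid F9 and the 2Z acid F10; methylation with TMSCHN2 (MeOH/toluene) then gives 9 and its 2Z isomer F11, both competent substrates for steps 7–9.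

3. Step 3.
   - What may go wrong: on this α-methyl-branched allylic alcohol, dehydrogenation and turnover may be incomplete, the transient enal may undergo conjugate reduction, or enantiofacial discrimination may be insufficient.
   - Fallback, setting out from 3 and returning at 5: 3 is oxidised with MnO2 (CH2Cl2) to (2E,6E,10E)-12-(tert-butyldimethylsilyloxy)-2,6,10-trimethyldodeca-2,6,10-trienal F12 (also the over-oxidation product of step 2, so that material is recovered too). F12 is then treated with stoichiometric (+)-Ipc2B(allyl), derived from (−)-α-pinene and generated from (+)-Ipc2BOMe and allylmagnesium bromide, in Et2O at −78 °C, followed by oxidative work-up (NaOH, H2O2) (Brown allylboration; reagent-controlled, Re-face delivery expected by analogy to give the 13R alcohol 5).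

**Further compounds**

F1 | step 9 | (4R,5E,9E,13E)-15-hydroxy-5,9,13-trimethylpentadeca-1,5,9,13-tetraen-4-yl acetate | OC/C=C(\C)CC/C=C(\C)CC/C=C(\C)[C@H](OC(C)=O)CC=C
F2 | step 9 | (4R,5E,9E,13E)-5,9,13-trimethyl-15-oxopentadeca-1,5,9,13-tetraen-4-yl acetate | O=C/C=C(\C)CC/C=C(\C)CC/C=C(\C)[C@H](OC(C)=O)CC=C
F3 | step 9 | methyl (2Z,5R,6E,10E,14E)-5-acetoxy-2-(bromomethyl)-6,10,14-trimethyl-16-oxohexadeca-2,6,10,14-tetraenoate | O=C/C=C(\C)CC/C=C(\C)CC/C=C(\C)[C@H](OC(C)=O)C/C=C(\CBr)C(=O)OC
F4 | step 6 | tert-butyl 2-(hydroxymethyl)prop-2-en-1-yl carbonate | C=C(CO)COC(=O)OC(C)(C)C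
F5 | step 6 | tert-butyl [(2Z,5R,6E,10E,14E)-5-acetoxy-16-(tert-butyldimethylsilyloxy)-2-(hydroxymethyl)-6,10,14-trimethylhexadeca-2,6,10,14-tetraen-1-yl] carbonate (C-14 cis to the carbonate arm) | CC(C)(C)[Si](C)(C)OC/C=C(\C)CC/C=C(\C)CC/C=C(\C)[C@H](OC(C)=O)C/C=C(\COC(=O)OC(C)(C)C)CO
F6 | step 6 | tert-butyl [(2E,5R,6E,10E,14E)-5-acetoxy-16-(tert-butyldimethylsilyloxy)-2-(hydroxymethyl)-6,10,14-trimethylhexadeca-2,6,10,14-tetraen-1-yl] carbonate (C-14 trans to the carbonate arm) | CC(C)(C)[Si](C)(C)OC/C=C(\C)CC/C=C(\C)CC/C=C(\C)[C@H](OC(C)=O)C/C=C(/COC(=O)OC(C)(C)C)CO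
F7 | step 6 | (2E,5R,6E,10E,14E)-5-acetoxy-2-[(tert-butoxycarbonyloxy)methyl]-16-(tert-butyldimethylsilyloxy)-6,10,14-trimethylhexadeca-2,6,10,14-tetraenal | CC(C)(C)[Si](C)(C)OC/C=C(\C)CC/C=C(\C)CC/C=C(\C)[C@H](OC(C)=O)C/C=C(\COC(=O)OC(C)(C)C)C=O
F8 | step 6 | (2Z,5R,6E,10E,14E)-5-acetoxy-2-[(tert-butoxycarbonyloxy)methyl]-16-(tert-butyldimethylsilyloxy)-6,10,14-trimethylhexadeca-2,6,10,14-tetraenal | CC(C)(C)[Si](C)(C)OC/C=C(\C)CC/C=C(\C)CC/C=C(\C)[C@H](OC(C)=O)C/C=C(/COC(=O)OC(C)(C)C)C=O
F9 | step 6 | (2E,5R,6E,10E,14E)-5-acetoxy-2-[(tert-butoxycarbonyloxy)methyl]-16-(tert-butyldimethylsilyloxy)-6,10,14-trimethylhexadeca-2,6,10,14-tetraenoic acid | CC(C)(C)[Si](C)(C)OC/C=C(\C)CC/C=C(\C)CC/C=C(\C)[C@H](OC(C)=O)C/C=C(\COC(=O)OC(C)(C)C)C(=O)O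
F10 | step 6 | (2Z,5R,6E,10E,14E)-5-acetoxy-2-[(tert-butoxycarbonyloxy)methyl]-16-(tert-butyldimethylsilyloxy)-6,10,14-trimethylhexadeca-2,6,10,14-tetraenoic acid | CC(C)(C)[Si](C)(C)OC/C=C(\C)CC/C=C(\C)CC/C=C(\C)[C@H](OC(C)=O)C/C=C(/COC(=O)OC(C)(C)C)C(=O)O
F11 | step 6 | methyl (2Z,5R,6E,10E,14E)-5-acetoxy-2-[(tert-butoxycarbonyloxy)methyl]-16-(tert-butyldimethylsilyloxy)-6,10,14-trimethylhexadeca-2,6,10,14-tetraenoate (2Z isomer of 9) | CC(C)(C)[Si](C)(C)OC/C=C(\C)CC/C=C(\C)CC/C=C(\C)[C@H](OC(C)=O)C/C=C(/COC(=O)OC(C)(C)C)C(=O)OC
F12 | step 3 | (2E,6E,10E)-12-(tert-butyldimethylsilyloxy)-2,6,10-trimethyldodeca-2,6,10-trienal | CC(C)(C)[Si](C)(C)OC/C=C(\C)CC/C=C(\C)CC/C=C(\C)C=O
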